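The closed vessel holds 0.050 M of starting material, and the quick number reckoned here is the one for its late contents.

| setting | west | south-west | north-west | flask |
|---|---|---|---|---|
| starting material | 0.050 M | 0.050 M | 0.10 M | 0.050 M |
| first nucleophile | 1.2 equiv | 1.2 equiv | 1.2 equiv | 1.20 equiv |
| second nucleophile | 0.55 equiv | 0.83 equiv | 1.1 equiv | 1.10 equiv |
| remark | run made earlier | run made earlier | run made earlier |  |
| time |  |  |  | 12 h |

| run | time / h | target / % | other capture product / % |
|---|---|---|---|
| west | 0.833 | 49.9 | 21.7 |
| west | 1.33 | 48.2 | 27.3 |
| west | 2.00 | 45.2 | 32.0 |
| west | 2.50 | 43.8 | 35.8 |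
| west | 4.00 | 39.7 | 42.6 |
| west | 6.00 | 36.0 | 46.0 |
| west | 10.0 | 33.4 | 51.3 |
| south-west | 0.500 | 42.6 | 20.4 |
| south-west | 1.33 | 42.6 | 36.9 |
| south-west | 2.50 | 36.6 | 47.1 |
| south-west | 4.00 | 30.6 | 56.5 |
| south-west | 6.00 | 26.9 | 63.4 |
| south-west | 8.00 | 24.2 | 66.3 |
| south-west | 10.0 | 20.1 | 70.0 |
| north-west | 2.00 | 33.9 | 52.7 |
| north-west | 4.00 | 24.8 | 66.9 |
| north-west | 6.00 | 18.7 | 73.2 |
| north-west | 8.00 | 16.6 | 79.1 |
| north-west | 10.0 | 12.9 | 81.6 |

(standard deviation of a reading: 0.5 percentage points)

- ratio of target to other capture product at 2.5 min
- ratio of target to other capture product at 40 min
- ratio of target to other capture product at 12 h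
- which of target and other capture product there is more of at 12 h

- on the list of suspects stand: second nucleophile + intermediate -> other capture product; target <-> isomer of the product; first nucleophile + intermediate <-> target; starting material -> intermediate

The end state comes first. Of the suspected steps, capture by the second nucleophile has no way back, and the flask's 1.10 equiv covers the starting material, so target is a way-station and other capture product the sink.

The approach comes next. The south-west run shows target ahead at its first reading, 42.6% against 20.4%, so first nucleophile evidently captures intermediate readily. Target then leaks back through intermediate at a pseudo-first-order rate λ, taken here as proportional to s, the second nucleophile left over the free first nucleophile, and volume cancels in s.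

In the north-west run, target between 4.00 h and 10.0 h gives λ = 0.109 /h. With mean other capture product 74.2%, and everything else counted as holding first nucleophile, s = 0.379. The leak constant κ = λ/s, the fractional loss of target per hour at equal amounts of the two nucleophiles, reads about 0.287 /h.

The flask has north-west's equivalents at half its concentration. Taken on north-west's clock from its last reading, it leaks by my reckoning at 0.0803 /h; with the remaining material falling in step with target, that gives target 11.0% and a ratio of 0.130 at 12 h.

Your forecast reads 2.2, 1.45 and 0.15, with other capture product ahead; its ground for the late figure is “Partitioning is then nearly the same, but more material sits as free I, so it lags slightly”. My figure is lower.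

The flask gives 2.90, 1.37 and 0.134, with other capture product ahead.

    second nucleophile + intermediate → other capture product (k = 0.0225 /M/s)
    target ⇌ isomer of the product (K = 0.306, k = 3.58 × 10⁻⁴ /s)
    first nucleophile + intermediate ⇌ target (K = 177 /M, k = 0.0627 /M/s)
    starting material → intermediate (k = 0.00107 /s)

At 12.0 h the flask holds target 11.3% and other capture product 84.1%, with 23.6% of the second nucleophile's charge and 87.7% of the first's free, so κ puts its leak then at 0.0708 /h. A neighbouring flask charged with 0.280 equiv of second nucleophile keeps, at that time, 0.587% of that charge and 47.7% of its first nucleophile, so κ puts its leak far lower, at 8.24 × 10⁻⁴ /h, and its target stands at 48.0%.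

The runs are simulated from invented constants; the scatter is artificial.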